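The indane five-membered ring is cut at two bonds: aryl C6a–C7 (the benzylic CH2) and the cyclobutane/cyclopentane fusion bond C2a–C7a. Both are made from a trans-4,5-diaryl-2-diazo-3,3-dimethylcyclopentanone. Photochemical Wolff ring contraction moves the aryl-bearing carbon onto the carbene carbon (C2a–C7a, cyclobutane formed), and the resulting ketene, protonated to an acylium ion, acylates ring A (C6a–C7). The step exploits that C6a lies ortho and para to the two oxygens of ring A and that C7 can be carried as a carbonyl, which afterwards directs the selective C6 demethylation and is then reduced away.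

Key step: step 6

Remark: the tricycle is numbered as 2,2a,7,7a-tetrahydro-1H-cyclobuta[a]indene. C1 is CMe2, C2 is the CH bearing the catechol ring B, C2a and C7a are the ring-fusion CH, C7 is the benzylic CH2, and C2b–C6a are ring A (C3 prenyl, C4 OMe, C6 OH). The sense of induction in step 1 is assumed from the established facial model for cyclopent-2-enone.

Step 1
Reactants: 1 4,4-dimethylcyclopent-2-en-1-one; 2 1,3-benzodioxol-5-ylboronic acid
Product: 3 (3S)-3-(1,3-benzodioxol-5-yl)-4,4-dimethylcyclopentan-1-one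
Conditions: Rh(acac)(C2H4)2 (3 mol %), (R)-BINAP (3.3 mol %), 2 (2.5 equiv), dioxane/H2O 10:1, 100 °C
Reagents that add atoms: none
Why: Hayashi–Miyaura asymmetric conjugate addition, in which the aryl species of monovalent rhodium inserts the enone on the face fixed by (R)-BINAP; the descriptor is S here because the gem-dimethyl carbon outranks C2, and this β-stereocentre cannot epimerise later.

Step 2
Reactants: 3 (3S)-3-(1,3-benzodioxol-5-yl)-4,4-dimethylcyclopentan-1-one; 4 1-bromo-3,5-dimethoxybenzene
Product: 5 (2R,3S)-3-(1,3-benzodioxol-5-yl)-2-(3,5-dimethoxyphenyl)-4,4-dimethylcyclopentan-1-one (aryl groups trans)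
Conditions: Pd(OAc)2 (2 mol %), XPhos (4 mol %), NaOtBu (1.3 equiv), toluene, 70 °C; then DBU (cat.), CH2Cl2, rt
Reagents that add atoms: none
Why: Palladium-catalysed α-arylation of the ketone enolate should prefer the methylene next to the tertiary C3 over the neopentyl-type methylene next to the quaternary carbon, and base equilibration through the enol places the new aryl trans to the C3 aryl (thermodynamic control by the fixed C3 centre).

Step 3
Reactants: 5 (2R,3S)-3-(1,3-benzodioxol-5-yl)-2-(3,5-dimethoxyphenyl)-4,4-dimethylcyclopentan-1-one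
Product: 6 (2R,3S)-3-(1,3-benzodioxol-5-yl)-2-(2-bromo-3,5-dimethoxyphenyl)-4,4-dimethylcyclopentan-1-one
Conditions: NBS (1.0 equiv), MeCN, 0 °C
Reagents that add atoms: N-bromosuccinimide, O=C1CCC(=O)N1Br
Why: Electrophilic aromatic bromination should occur on the 3,5-dimethoxyphenyl ring, by far the most electron-rich arene, at the position ortho to the alkyl group and para to a methoxy group (the two such positions are equivalent), as is usual for 3,5-dimethoxybenzyl derivatives.

Step 4
Reactants: 6 (2R,3S)-3-(1,3-benzodioxol-5-yl)-2-(2-bromo-3,5-dimethoxyphenyl)-4,4-dimethylcyclopentan-1-one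
Product: 7 (2R,3R,5Z)-3-(1,3-benzodioxol-5-yl)-2-(2-bromo-3,5-dimethoxyphenyl)-5-(hydroxymethylidene)-4,4-dimethylcyclopentan-1-one (same spatial arrangement as 6; the C3 descriptor changes only formally)
Conditions: HCO2Et (5 equiv), NaH (3 equiv), EtOH (cat.), THF, 0 °C to rt; aq. HCl work-up
Reagents that add atoms: ethyl formate, CCOC=O
Why: Claisen formylation ends at the C5 methylene because only there can the stabilised β-ketoaldehyde enolate form (C2 is a methine), and the C2 centre stays in its thermodynamic trans arrangement under the basic conditions.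

Step 5
Reactants: 7 (2R,3R,5Z)-3-(1,3-benzodioxol-5-yl)-2-(2-bromo-3,5-dimethoxyphenyl)-5-(hydroxymethylidene)-4,4-dimethylcyclopentan-1-one
Product: 8 (4R,5R)-4-(1,3-benzodioxol-5-yl)-5-(2-bromo-3,5-dimethoxyphenyl)-2-diazo-3,3-dimethylcyclopentan-1-one
Conditions: 4-acetamidobenzenesulfonyl azide (1.2 equiv), Et3N (2 equiv), MeCN, 0 °C to rt
Reagents that add atoms: 4-acetamidobenzenesulfonyl azide, CC(=O)Nc1ccc(cc1)S(=O)(=O)N=[N+]=[N-]
Why: Regitz deformylative diazo transfer, in which the azide adds to the enolate and the adduct fragments with loss of the formyl group as the N-formylsulfonamide, should place the diazo group on the carbon between the carbonyl and the quaternary centre without touching the stereocentres.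

Step 6
Reactants: 8 (4R,5R)-4-(1,3-benzodioxol-5-yl)-5-(2-bromo-3,5-dimethoxyphenyl)-2-diazo-3,3-dimethylcyclopentan-1-one
Product: 10 (2S,2aS,7aS)-2-(1,3-benzodioxol-5-yl)-3-bromo-4,6-dimethoxy-1,1-dimethyl-1,2,2a,7a-tetrahydro-7H-cyclobuta[a]inden-7-one, via cyclobutylidene ketene 9 (not isolated)
Conditions: hν (450 nm LEDs), CH2Cl2 (0.01 M, degassed), −20 °C, until the diazo ketone is consumed; then TfOH (10 mol %), −20 to 0 °C, same flask
Reagents that add atoms: none
Why: Photoexcitation of the cyclic, s-Z-locked α-diazo ketone expels N2 and, in a concerted Wolff 1,2-shift, the aryl-bearing ring carbon migrates with retention from the carbonyl carbon to the diazo carbon, which contracts the cyclopentanone to ketene 9 and forms the C2a–C7a bond. Catalytic acid then protonates the ketene at C7a to an acylium ion, which attacks the only free ortho position of the neighbouring aryl ring (ortho to one methoxy group, para to the other) in a 5-exo Friedel–Crafts acylation that forms C6a–C7 and returns the proton. The closest known reactions are the ring-contractive Wolff rearrangement of 2-diazocyclopentanones and the Friedel–Crafts acylation of arenes by ketene-derived acylium ions, so the cyclobutane arises by ring contraction and not by a four-membered cyclisation. The new stereocentre C7a is dictated by the cis 4/5 fusion that the short tether enforces and is therefore relayed from C2a, whose configuration is retained in the migration; protonation on the wrong face is reversible through the ketene. The step needs acylation of ring A rather than of the benzodioxole ring, which the far higher nucleophilicity of the dimethoxyaryl position and the five-membered (not bridged six-membered) closure should secure, and it needs the Wolff shift rather than a 1,2-methyl shift, which the locked geometry and photochemical activation favour.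

Step 7
Reactants: 10 (2S,2aS,7aS)-2-(1,3-benzodioxol-5-yl)-3-bromo-4,6-dimethoxy-1,1-dimethyl-1,2,2a,7a-tetrahydro-7H-cyclobuta[a]inden-7-one
Product: 11 (2S,2aS,7aS)-3-bromo-2-(3,4-dihydroxyphenyl)-6-hydroxy-4-methoxy-1,1-dimethyl-1,2,2a,7a-tetrahydro-7H-cyclobuta[a]inden-7-one
Conditions: BCl3 (6 equiv), CH2Cl2, −78 °C to rt; H2O work-up
Reagents that add atoms: none
Why: Lewis acid ether cleavage, in which BCl3 chelated between the C7 carbonyl and the peri C6 methoxy oxygen should cleave that methyl ether selectively and also open the methylenedioxy acetal to the catechol, while the non-chelated C4 methoxy group is left; no stereocentre is touched.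

Step 8
Reactants: 11 (2S,2aS,7aS)-3-bromo-2-(3,4-dihydroxyphenyl)-6-hydroxy-4-methoxy-1,1-dimethyl-1,2,2a,7a-tetrahydro-7H-cyclobuta[a]inden-7-one
Product: 12 4-[(2S,2aR,7aS)-3-bromo-6-hydroxy-4-methoxy-1,1-dimethyl-2,2a,7,7a-tetrahydro-1H-cyclobuta[a]inden-2-yl]benzene-1,2-diol
Conditions: Et3SiH (6 equiv), TFA/CH2Cl2 1:2, 0 °C to rt
Reagents that add atoms: none
Why: Ionic hydrogenation (Kursanov–Parnes) of the electron-rich aryl ketone should proceed through a benzylic cation stabilised by the ortho hydroxy and para methoxy groups that takes up hydride twice to give the C7 methylene; the aryl bromide survives and the strongly stabilised cation should not trigger cyclobutylcarbinyl ring expansion.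

Step 9
Reactants: 12 4-[(2S,2aR,7aS)-3-bromo-6-hydroxy-4-methoxy-1,1-dimethyl-2,2a,7,7a-tetrahydro-1H-cyclobuta[a]inden-2-yl]benzene-1,2-diol; 13 tributyl(3-methylbut-2-en-1-yl)stannane
Product: 14 4-[(2S,2aR,7aS)-6-hydroxy-4-methoxy-1,1-dimethyl-3-(3-methylbut-2-en-1-yl)-2,2a,7,7a-tetrahydro-1H-cyclobuta[a]inden-2-yl]benzene-1,2-diol (CNP0236667.1)
Conditions: Pd(PPh3)4 (10 mol %), 13 (2 equiv), DMF (degassed), 95 °C
Reagents that add atoms: none
Why: Stille allylation (oxidative addition of zerovalent palladium into the aryl bromide, transmetalation with the prenylstannane, reductive elimination at the less hindered allyl terminus) should give the linear prenyl group under neutral conditions that tolerate the three free phenols.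

Compound list
1 | 4,4-dimethylcyclopent-2-en-1-one | CC1(C)CC(=O)C=C1 | starting material
2 | 1,3-benzodioxol-5-ylboronic acid | OB(O)c1ccc2OCOc2c1 | starting material
3 | (3S)-3-(1,3-benzodioxol-5-yl)-4,4-dimethylcyclopentan-1-one | O=C1CC(C)(C)[C@H](C1)c1ccc2OCOc2c1 | intermediate
4 | 1-bromo-3,5-dimethoxybenzene | COc1cc(Br)cc(OC)c1 | starting material
5 | (2R,3S)-3-(1,3-benzodioxol-5-yl)-2-(3,5-dimethoxyphenyl)-4,4-dimethylcyclopentan-1-one | COc1cc(OC)cc(c1)[C@@H]1C(=O)CC(C)(C)[C@H]1c1ccc2OCOc2c1 | intermediate
6 | (2R,3S)-3-(1,3-benzodioxol-5-yl)-2-(2-bromo-3,5-dimethoxyphenyl)-4,4-dimethylcyclopentan-1-one | COc1cc(OC)c(Br)c(c1)[C@@H]1C(=O)CC(C)(C)[C@H]1c1ccc2OCOc2c1 | intermediate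
7 | (2R,3R,5Z)-3-(1,3-benzodioxol-5-yl)-2-(2-bromo-3,5-dimethoxyphenyl)-5-(hydroxymethylidene)-4,4-dimethylcyclopentan-1-one | COc1cc(OC)c(Br)c(c1)[C@@H]1C(=O)/C(=C\O)C(C)(C)[C@H]1c1ccc2OCOc2c1 | intermediate
8 | (4R,5R)-4-(1,3-benzodioxol-5-yl)-5-(2-bromo-3,5-dimethoxyphenyl)-2-diazo-3,3-dimethylcyclopentan-1-one | COc1cc(OC)c(Br)c(c1)[C@@H]1C(=O)C(=[N+]=[N-])C(C)(C)[C@H]1c1ccc2OCOc2c1 | intermediate
9 | [(3R,4S)-3-(1,3-benzodioxol-5-yl)-4-(2-bromo-3,5-dimethoxyphenyl)-2,2-dimethylcyclobutylidene]methanone (ketene) | COc1cc(OC)c(Br)c(c1)[C@@H]1C(=C=O)C(C)(C)[C@H]1c1ccc2OCOc2c1 | intermediate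
10 | (2S,2aS,7aS)-2-(1,3-benzodioxol-5-yl)-3-bromo-4,6-dimethoxy-1,1-dimethyl-1,2,2a,7a-tetrahydro-7H-cyclobuta[a]inden-7-one | COc1cc(OC)c2c(c1Br)[C@@H]1[C@H](C2=O)C(C)(C)[C@H]1c1ccc2OCOc2c1 | intermediate
11 | (2S,2aS,7aS)-3-bromo-2-(3,4-dihydroxyphenyl)-6-hydroxy-4-methoxy-1,1-dimethyl-1,2,2a,7a-tetrahydro-7H-cyclobuta[a]inden-7-one | COc1cc(O)c2c(c1Br)[C@@H]1[C@H](C2=O)C(C)(C)[C@H]1c1ccc(O)c(O)c1 | intermediate
12 | 4-[(2S,2aR,7aS)-3-bromo-6-hydroxy-4-methoxy-1,1-dimethyl-2,2a,7,7a-tetrahydro-1H-cyclobuta[a]inden-2-yl]benzene-1,2-diol | COc1cc(O)c2c(c1Br)[C@@H]1[C@H](C2)C(C)(C)[C@H]1c1ccc(O)c(O)c1 | intermediate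
13 | tributyl(3-methylbut-2-en-1-yl)stannane | CCCC[Sn](CCCC)(CCCC)CC=C(C)C | starting material
14 | 4-[(2S,2aR,7aS)-6-hydroxy-4-methoxy-1,1-dimethyl-3-(3-methylbut-2-en-1-yl)-2,2a,7,7a-tetrahydro-1H-cyclobuta[a]inden-2-yl]benzene-1,2-diol | COc1cc(O)c2c(c1CC=C(C)C)[C@@H]1[C@H](C2)C(C)(C)[C@H]1c1ccc(O)c(O)c1 | target

Total step count: 9
Longest linear sequence: 9 steps (1 → 3 → 5 → 6 → 7 → 8 → 10 → 11 → 12 → 14)

Steps most likely to fail

Step 6. The ketene may be lost by dimerisation or by hydration with adventitious water before the ring closes, or the acid may open other pathways before acylation. The fallback makes the two bonds in separate flasks. It sets out from 8: irradiation (450 nm) in MeOH/CH2Cl2 traps the ketene as methyl (3S,4S)-3-(1,3-benzodioxol-5-yl)-4-(2-bromo-3,5-dimethoxyphenyl)-2,2-dimethylcyclobutane-1-carboxylate F1 (both C1 epimers). LiOH in THF/H2O gives the corresponding carboxylic acid F2. Activation with (COCl)2/cat. DMF and then SnCl4 in CH2Cl2 at −20 °C closes the five-membered ring by classical Friedel–Crafts acylation; the trans epimer should converge by enolisation of the acid chloride. The route is rejoined at 10.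

Step 2. Site selectivity of the enolate arylation may be poor (attack at the methylene next to the quaternary carbon, or double arylation). The fallback fixes the enolate regiochemistry in the conjugate addition itself. It sets out from 1: 1,4-addition of (1,3-benzodioxol-5-yl)zinc chloride F3 (from the commercial Grignard reagent and ZnCl2), catalysed by [RhCl((R)-BINAP)]2 in THF with Me3SiCl at 20 °C, should give {[(3S)-3-(1,3-benzodioxol-5-yl)-4,4-dimethylcyclopent-1-en-1-yl]oxy}trimethylsilane F4, with the enol double bond between C1 and C2. Arylation of this silyl enol ether with 4 (Pd(dba)2, P(t-Bu)3, ZnF2, CsF, DMF, 80 °C) followed by base equilibration then gives the trans ketone, returning to the route at 5.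

Step 9. Oxidative addition into the doubly ortho-substituted, electron-rich bromide may be slow, and the free catechol may sequester or reduce the catalyst. The fallback replaces the cross-coupling by an organocopper alkylation on a protected substrate. It sets out from 12: TBSCl/imidazole in DMF gives the tris(tert-butyldimethylsilyl) ether of 12 F5. Bromine–lithium exchange (t-BuLi, 2.1 equiv, THF, −78 °C), transmetalation with CuBr·SMe2 and alkylation with prenyl bromide give the tris(tert-butyldimethylsilyl) ether of 14 F6. TBAF in THF at 0 °C removes the silyl groups and the route comes back at 14.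

Further compounds
F1 | step 6 | methyl (3S,4S)-3-(1,3-benzodioxol-5-yl)-4-(2-bromo-3,5-dimethoxyphenyl)-2,2-dimethylcyclobutane-1-carboxylate (C1 epimers) | COc1cc(OC)c(Br)c(c1)[C@@H]1C(C(=O)OC)C(C)(C)[C@H]1c1ccc2OCOc2c1
F2 | step 6 | (3S,4S)-3-(1,3-benzodioxol-5-yl)-4-(2-bromo-3,5-dimethoxyphenyl)-2,2-dimethylcyclobutane-1-carboxylic acid (C1 epimers) | COc1cc(OC)c(Br)c(c1)[C@@H]1C(C(=O)O)C(C)(C)[C@H]1c1ccc2OCOc2c1
F3 | step 2 | (1,3-benzodioxol-5-yl)zinc chloride | Cl[Zn]c1ccc2OCOc2c1
F4 | step 2 | {[(3S)-3-(1,3-benzodioxol-5-yl)-4,4-dimethylcyclopent-1-en-1-yl]oxy}trimethylsilane | C[Si](C)(C)OC1=C[C@H](c2ccc3OCOc3c2)C(C)(C)C1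
F5 | step 9 | tris(tert-butyldimethylsilyl) ether of 12 | COc1cc(O[Si](C)(C)C(C)(C)C)c2c(c1Br)[C@@H]1[C@H](C2)C(C)(C)[C@H]1c1ccc(O[Si](C)(C)C(C)(C)C)c(O[Si](C)(C)C(C)(C)C)c1
F6 | step 9 | tris(tert-butyldimethylsilyl) ether of 14 | COc1cc(O[Si](C)(C)C(C)(C)C)c2c(c1CC=C(C)C)[C@@H]1[C@H](C2)C(C)(C)[C@H]1c1ccc(O[Si](C)(C)C(C)(C)C)c(O[Si](C)(C)C(C)(C)C)c1
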